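**Plan**

- Numbering: ring C1 (epoxide C–CH3), C2 (C=O), C3 (CH–O-senecioyl), C4 (CH–side chain), C5 (CH2), C6 (epoxide CH); side chain C1′H2=C2′–C3′H(O-angeloyl)–C4′H2–C5′H=C6′(CH3)2.
- Enabling feature: in the six-membered carbocycle the C1–C6 epoxide marks a former C=C lying between the ketone carbon C2 and the methylene C5, and C3/C4 are adjacent and trans. The ring is therefore a Diels–Alder retron: C2–C1=C6–C5 from a 1-oxygenated 2-methylbutadiene, C3–C4 from an E alkene.
- Retrosynthetic cuts, in order: C2=O to a silyl-protected carbinol; the C3′–O angelate; the C2′–C3′ bond (alkenyl triflate plus 4-methylpent-3-enal); the C3–O senecioate; the C3–O bond itself (from a C3 formyl group) together with the epoxide (from C1=C6); last, C4–C5 and C2–C3 in one cycloaddition.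
- Forward: the carbocycle is made first from the silyl dienol ether of tiglaldehyde and (2E)-4-oxopent-2-enal. One peracid step then gives the epoxide and the C3 oxygen. The senecioate, the side chain (grown from the acetyl group) and the angelate follow, and the C2 ketone is unveiled last.
- Stereochemistry: C3 and C4 (absolute, trans) come from the chiral amine catalyst and the E dienophile; the epoxide face from the temporary C2 silyloxy centre; C3′ from a chiral ligand on chromium; the Z angelate from angelic acid.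

Key step: step 3

Remark: in step 8 the ligand enantiomer is to be chosen so that the alkenylchromium species adds to the Re face of the aldehyde; both enantiomers are accessible from valinol.

**Route**

Step 1
Reactants: 1 2-methylfuran
Product: 3 (2E)-4-oxopent-2-enal, via (2Z)-4-oxopent-2-enal 2 (not isolated)
Conditions: NBS, NaHCO3, acetone/H2O (10:1), −15 °C; then pyridine, rt
Reagents that add atoms: water (O)
Why: Oxidative ring opening of a 2-alkylfuran (bromination at C5, addition of water, loss of HBr) should unmask the cis-ene-1,4-dicarbonyl, which pyridine isomerises to the more stable E isomer; no stereocentre is formed.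

Step 2
Reactants: 4 tiglaldehyde [(2E)-2-methylbut-2-enal]
Product: 5 tert-butyl(dimethyl){[(1E)-2-methylbuta-1,3-dien-1-yl]oxy}silane
Conditions: TBSOTf, Et3N, Et2O, 0 °C to rt
Reagents that add atoms: tert-butyldimethylsilyl trifluoromethanesulfonate (CC(C)(C)[Si](C)(C)OS(=O)(=O)C(F)(F)F)
Why: Silyl dienol ether formation by γ-deprotonation of the O-silylated enal in its s-trans conformation should place the silyloxy group trans to the vinyl group, which gives the (1E)-diene needed for cycloaddition.

Step 3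
Reactants: 3 (2E)-4-oxopent-2-enal; 5 tert-butyl(dimethyl){[(1E)-2-methylbuta-1,3-dien-1-yl]oxy}silane
Product: 8 (1S,2S,6R)-6-acetyl-2-[(tert-butyldimethylsilyl)oxy]-3-methylcyclohex-3-ene-1-carbaldehyde, via dienophile iminium chloride 6 (not isolated), via cycloadduct iminium chloride 7 (not isolated)
Conditions: (5R)-5-benzyl-2,2,3-trimethylimidazolidin-4-one hydrochloride (20 mol %), MeCN/H2O (95:5), −20 °C
Reagents that add atoms: none
Why: The amine salt condenses only with the aldehyde of 3 to give the (E)-iminium ion 6, whose lowered LUMO lets diene 5 add across the enal C=C in an asynchronous concerted Diels–Alder reaction, after which hydrolysis of iminium 7 releases 8 and the catalyst. The closest known reaction type is the imidazolidinone-catalysed enantioselective Diels–Alder reaction of enals with acyclic 1-oxygenated dienes such as 1-acetoxybutadiene. The cyclohexene ring closes by intermolecular [4+2] cycloaddition, the CH2 terminus of the diene bonding to the acetyl-bearing carbon and the silyloxy-bearing terminus to the formyl-bearing carbon. The formyl and acetyl groups end up trans because the E geometry of the dienophile is transferred suprafacially, the silyloxy group ends up cis to the formyl group through the transition state that is endo with respect to the iminium unit, and the absolute configuration follows from the benzyl group of the (5R) catalyst, which covers the Si face at the α-carbon so that the diene adds to the Re face. The step needs regioselectivity (the nucleophilic CH2 end of the 1-silyloxydiene must attack β to the aldehyde and not β to the ketone), and this is secured because only the aldehyde is turned into the far more electron-poor iminium ion. It also needs the (1E) geometry of 5 and a silyl group bulky enough to survive the wet, weakly acidic medium, which is why TBS is used.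

Step 4
Reactants: 8 (1S,2S,6R)-6-acetyl-2-[(tert-butyldimethylsilyl)oxy]-3-methylcyclohex-3-ene-1-carbaldehyde
Product: 11 1-[(1S,2S,3S,4R,6S)-2-[(tert-butyldimethylsilyl)oxy]-3-hydroxy-1-methyl-7-oxabicyclo[4.1.0]heptan-4-yl]ethan-1-one, via epoxy aldehyde 9 (not isolated), via epoxy formate 10 (not isolated)
Conditions: mCPBA (2.5 equiv), CH2Cl2, 0 °C to rt; then KHCO3 (cat.), MeOH, 0 °C
Reagents that add atoms: 3-chloroperoxybenzoic acid (OOC(=O)c1cccc(Cl)c1)
Why: Peracid epoxidation of the trisubstituted ring alkene is expected anti to the C2 silyloxy group (held pseudoaxial by allylic 1,2-strain with the vinylic methyl), so the oxirane should form trans to OTBS and cis to the acetyl group, while Baeyer–Villiger oxidation of the α-branched aldehyde migrates the secondary ring carbon with retention to give the formate, which bicarbonate-catalysed methanolysis cleaves to the C3 alcohol under conditions too mild for 1,2-silyl migration.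

Step 5
Reactants: 11 1-[(1S,2S,3S,4R,6S)-2-[(tert-butyldimethylsilyl)oxy]-3-hydroxy-1-methyl-7-oxabicyclo[4.1.0]heptan-4-yl]ethan-1-one; 12 3-methylbut-2-enoyl chloride
Product: 13 (1S,2S,3S,4R,6S)-4-acetyl-2-[(tert-butyldimethylsilyl)oxy]-1-methyl-7-oxabicyclo[4.1.0]heptan-3-yl 3-methylbut-2-enoate
Conditions: pyridine, DMAP (cat.), CH2Cl2, 0 °C to rt
Reagents that add atoms: none
Why: DMAP-catalysed acylation of the secondary alcohol with the acid chloride in pyridine (no trialkylamine, to avoid deconjugation through the vinylketene) should give the senecioate without touching any stereocentre.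

Step 6
Reactants: 13 (1S,2S,3S,4R,6S)-4-acetyl-2-[(tert-butyldimethylsilyl)oxy]-1-methyl-7-oxabicyclo[4.1.0]heptan-3-yl 3-methylbut-2-enoate
Product: 15 (1S,2S,3S,4R,6S)-2-[(tert-butyldimethylsilyl)oxy]-1-methyl-4-{1-[(trifluoromethanesulfonyl)oxy]ethenyl}-7-oxabicyclo[4.1.0]heptan-3-yl 3-methylbut-2-enoate, via potassium enolate 14 (not isolated)
Conditions: KN(SiMe3)2 (1.1 equiv), THF, −78 °C; then PhNTf2, −78 to −40 °C
Reagents that add atoms: N-phenylbis(trifluoromethanesulfonimide) (O=S(=O)(N(c1ccccc1)S(=O)(=O)C(F)(F)F)C(F)(F)F)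
Why: Kinetic deprotonation of the methyl ketone at the unhindered methyl group by a bulky amide base and O-triflation of the terminal enolate (enol triflate formation) should give the 1,1-disubstituted alkenyl triflate; the terminal enolate cannot expel the β-acyloxy group, and C4 is not touched.

Step 7
Reactants: 16 4-methylpent-3-en-1-ol
Product: 17 4-methylpent-3-enal
Conditions: Dess–Martin periodinane, NaHCO3, CH2Cl2, 0 °C to rt; used at once as a solution
Reagents that add atoms: none
Why: Dess–Martin oxidation under buffered, non-basic conditions should give the β,γ-unsaturated aldehyde without migration of the double bond into conjugation.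

Step 8
Reactants: 15 (1S,2S,3S,4R,6S)-2-[(tert-butyldimethylsilyl)oxy]-1-methyl-4-{1-[(trifluoromethanesulfonyl)oxy]ethenyl}-7-oxabicyclo[4.1.0]heptan-3-yl 3-methylbut-2-enoate; 17 4-methylpent-3-enal
Product: 19 (1S,2S,3S,4S,6S)-2-[(tert-butyldimethylsilyl)oxy]-4-[(3S)-3-hydroxy-6-methylhepta-1,5-dien-2-yl]-1-methyl-7-oxabicyclo[4.1.0]heptan-3-yl 3-methylbut-2-enoate, via alkenylchromium dichloride 18 (not isolated)
Conditions: CrCl2 (4 equiv), N-[2-(4-isopropyl-4,5-dihydro-1,3-oxazol-2-yl)-6-methylphenyl]methanesulfonamide (single enantiomer, 4.4 equiv), Et3N (4.4 equiv), NiCl2 (cat.), THF, rt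
Reagents that add atoms: none
Why: In this Nozaki–Hiyama–Kishi coupling zerovalent nickel inserts into the C–OTf bond, the alkenyl group passes to trivalent chromium and adds to the aldehyde in the presence of esters, epoxide and silyl ether, and the chromium-bound oxazoline sulfonamide ligand should direct addition to the Re face of the aldehyde (reagent control), which sets the (3S) carbinol centre.

Step 9
Reactants: 19 (1S,2S,3S,4S,6S)-2-[(tert-butyldimethylsilyl)oxy]-4-[(3S)-3-hydroxy-6-methylhepta-1,5-dien-2-yl]-1-methyl-7-oxabicyclo[4.1.0]heptan-3-yl 3-methylbut-2-enoate; 20 angelic acid [(2Z)-2-methylbut-2-enoic acid]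
Product: 22 (1S,2S,3S,4S,6S)-2-[(tert-butyldimethylsilyl)oxy]-1-methyl-4-[(3S)-6-methyl-3-{[(2Z)-2-methylbut-2-enoyl]oxy}hepta-1,5-dien-2-yl]-7-oxabicyclo[4.1.0]heptan-3-yl 3-methylbut-2-enoate, via mixed anhydride 21 (not isolated)
Conditions: 20, 2,4,6-trichlorobenzoyl chloride, Et3N, toluene, rt; then 19, toluene, 75 °C (no DMAP)
Reagents that add atoms: none
Why: Yamaguchi esterification through the preformed mixed anhydride, run without DMAP, is the established way to acylate hindered secondary alcohols with angelic acid without Z to E isomerisation to the tiglate, and the carbinol configuration is kept because its C–O bond is not broken.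

Step 10
Reactants: 22 (1S,2S,3S,4S,6S)-2-[(tert-butyldimethylsilyl)oxy]-1-methyl-4-[(3S)-6-methyl-3-{[(2Z)-2-methylbut-2-enoyl]oxy}hepta-1,5-dien-2-yl]-7-oxabicyclo[4.1.0]heptan-3-yl 3-methylbut-2-enoate
Product: 23 (1R,2S,3S,4S,6S)-2-hydroxy-1-methyl-4-[(3S)-6-methyl-3-{[(2Z)-2-methylbut-2-enoyl]oxy}hepta-1,5-dien-2-yl]-7-oxabicyclo[4.1.0]heptan-3-yl 3-methylbut-2-enoate
Conditions: HF·pyridine, pyridine, THF, 0 °C to rt
Reagents that add atoms: none
Why: Fluoride cleavage of the secondary TBS ether with pyridine-buffered HF·pyridine is a standard desilylation under which trisubstituted epoxides and enoate esters are known to survive and acyl migration from the neighbouring ester should be slow (the C1 descriptor changes from S to R only because the priorities change when silicon is lost; no bond at C1 is touched).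

Step 11
Reactants: 23 (1R,2S,3S,4S,6S)-2-hydroxy-1-methyl-4-[(3S)-6-methyl-3-{[(2Z)-2-methylbut-2-enoyl]oxy}hepta-1,5-dien-2-yl]-7-oxabicyclo[4.1.0]heptan-3-yl 3-methylbut-2-enoate
Product: 24 (1S,3S,4S,6S)-1-methyl-4-[(3S)-6-methyl-3-{[(2Z)-2-methylbut-2-enoyl]oxy}hepta-1,5-dien-2-yl]-2-oxo-7-oxabicyclo[4.1.0]heptan-3-yl 3-methylbut-2-enoate (the target)
Conditions: Dess–Martin periodinane, NaHCO3, CH2Cl2, 0 °C to rt
Reagents that add atoms: none
Why: Buffered Dess–Martin oxidation of the secondary alcohol should give the ketone without epimerising the adjacent acyloxy-bearing C3 or opening the epoxide, and it removes the auxiliary C2 stereocentre that steered the epoxidation.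

**Compound list**

1 | 2-methylfuran | Cc1ccco1 | starting material
2 | (2Z)-4-oxopent-2-enal | CC(=O)/C=C\C=O | intermediate
3 | (2E)-4-oxopent-2-enal | CC(=O)/C=C/C=O | intermediate
4 | tiglaldehyde, (2E)-2-methylbut-2-enal | C/C=C(\C)C=O | starting material
5 | tert-butyl(dimethyl){[(1E)-2-methylbuta-1,3-dien-1-yl]oxy}silane | C=C/C(C)=C/O[Si](C)(C)C(C)(C)C | intermediate
6 | (5R)-5-benzyl-2,2,3-trimethyl-4-oxo-1-[(1E,2E)-4-oxopent-2-en-1-ylidene]imidazolidin-1-ium chloride | CC(=O)/C=C/C=[N+]1/C(C)(C)N(C)C(=O)[C@H]1Cc2ccccc2.[Cl-] | intermediate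
7 | (E)-iminium chloride of aldehyde 8 with the (5R) catalyst (ring configuration as in 8) | CC(=O)[C@@H]1CC=C(C)[C@@H](O[Si](C)(C)C(C)(C)C)[C@H]1/C=[N+]2/C(C)(C)N(C)C(=O)[C@H]2Cc3ccccc3.[Cl-] | intermediate
8 | (1S,2S,6R)-6-acetyl-2-[(tert-butyldimethylsilyl)oxy]-3-methylcyclohex-3-ene-1-carbaldehyde (CHO and OTBS cis, acetyl trans to CHO) | CC(=O)[C@@H]1CC=C(C)[C@@H](O[Si](C)(C)C(C)(C)C)[C@H]1C=O | intermediate
9 | (1S,2S,3S,4R,6S)-4-acetyl-2-[(tert-butyldimethylsilyl)oxy]-1-methyl-7-oxabicyclo[4.1.0]heptane-3-carbaldehyde (epoxide trans to OTBS) | CC(=O)[C@@H]1C[C@@H]2O[C@]2(C)[C@@H](O[Si](C)(C)C(C)(C)C)[C@H]1C=O | intermediate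
10 | (1S,2S,3S,4R,6S)-4-acetyl-2-[(tert-butyldimethylsilyl)oxy]-1-methyl-7-oxabicyclo[4.1.0]heptan-3-yl formate | CC(=O)[C@@H]1C[C@@H]2O[C@]2(C)[C@@H](O[Si](C)(C)C(C)(C)C)[C@H]1OC=O | intermediate
11 | 1-[(1S,2S,3S,4R,6S)-2-[(tert-butyldimethylsilyl)oxy]-3-hydroxy-1-methyl-7-oxabicyclo[4.1.0]heptan-4-yl]ethan-1-one | CC(=O)[C@@H]1C[C@@H]2O[C@]2(C)[C@@H](O[Si](C)(C)C(C)(C)C)[C@H]1O | intermediate
12 | 3-methylbut-2-enoyl chloride (senecioyl chloride) | CC(C)=CC(=O)Cl | starting material
13 | (1S,2S,3S,4R,6S)-4-acetyl-2-[(tert-butyldimethylsilyl)oxy]-1-methyl-7-oxabicyclo[4.1.0]heptan-3-yl 3-methylbut-2-enoate | CC(=O)[C@@H]1C[C@@H]2O[C@]2(C)[C@@H](O[Si](C)(C)C(C)(C)C)[C@H]1OC(=O)C=C(C)C | intermediate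
14 | potassium terminal enolate of methyl ketone 13 | C=C([O-])[C@@H]1C[C@@H]2O[C@]2(C)[C@@H](O[Si](C)(C)C(C)(C)C)[C@H]1OC(=O)C=C(C)C.[K+] | intermediate
15 | (1S,2S,3S,4R,6S)-2-[(tert-butyldimethylsilyl)oxy]-1-methyl-4-{1-[(trifluoromethanesulfonyl)oxy]ethenyl}-7-oxabicyclo[4.1.0]heptan-3-yl 3-methylbut-2-enoate | C=C(OS(=O)(=O)C(F)(F)F)[C@@H]1C[C@@H]2O[C@]2(C)[C@@H](O[Si](C)(C)C(C)(C)C)[C@H]1OC(=O)C=C(C)C | intermediate
16 | 4-methylpent-3-en-1-ol | CC(C)=CCCO | starting material
17 | 4-methylpent-3-enal | CC(C)=CCC=O | intermediate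
18 | alkenylchromium dichloride derived from triflate 15 (Cr in place of OTf) | C=C([Cr](Cl)Cl)[C@@H]1C[C@@H]2O[C@]2(C)[C@@H](O[Si](C)(C)C(C)(C)C)[C@H]1OC(=O)C=C(C)C | intermediate
19 | (1S,2S,3S,4S,6S)-2-[(tert-butyldimethylsilyl)oxy]-4-[(3S)-3-hydroxy-6-methylhepta-1,5-dien-2-yl]-1-methyl-7-oxabicyclo[4.1.0]heptan-3-yl 3-methylbut-2-enoate | C=C([C@H](CC=C(C)C)O)[C@@H]1C[C@@H]2O[C@]2(C)[C@@H](O[Si](C)(C)C(C)(C)C)[C@H]1OC(=O)C=C(C)C | intermediate
20 | angelic acid, (2Z)-2-methylbut-2-enoic acid | C/C=C(/C)C(=O)O | starting material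
21 | (2Z)-2-methylbut-2-enoic 2,4,6-trichlorobenzoic anhydride | C/C=C(/C)C(=O)OC(=O)c1c(Cl)cc(Cl)cc1Cl | intermediate
22 | (1S,2S,3S,4S,6S)-2-[(tert-butyldimethylsilyl)oxy]-1-methyl-4-[(3S)-6-methyl-3-{[(2Z)-2-methylbut-2-enoyl]oxy}hepta-1,5-dien-2-yl]-7-oxabicyclo[4.1.0]heptan-3-yl 3-methylbut-2-enoate | C=C([C@H](CC=C(C)C)OC(=O)/C(C)=C\C)[C@@H]1C[C@@H]2O[C@]2(C)[C@@H](O[Si](C)(C)C(C)(C)C)[C@H]1OC(=O)C=C(C)C | intermediate
23 | (1R,2S,3S,4S,6S)-2-hydroxy-1-methyl-4-[(3S)-6-methyl-3-{[(2Z)-2-methylbut-2-enoyl]oxy}hepta-1,5-dien-2-yl]-7-oxabicyclo[4.1.0]heptan-3-yl 3-methylbut-2-enoate | C=C([C@H](CC=C(C)C)OC(=O)/C(C)=C\C)[C@@H]1C[C@@H]2O[C@]2(C)[C@@H](O)[C@H]1OC(=O)C=C(C)C | intermediate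
24 | (1S,3S,4S,6S)-1-methyl-4-[(3S)-6-methyl-3-{[(2Z)-2-methylbut-2-enoyl]oxy}hepta-1,5-dien-2-yl]-2-oxo-7-oxabicyclo[4.1.0]heptan-3-yl 3-methylbut-2-enoate | C=C([C@H](CC=C(C)C)OC(=O)/C(C)=C\C)[C@@H]1C[C@@H]2O[C@]2(C)C(=O)[C@H]1OC(=O)C=C(C)C | target

**Count and risks**

Total step count: 11. Longest linear sequence: 9 steps (steps 1, 3, 4, 5, 6, 8, 9, 10, 11).

Most likely to fail:

1. Step 3. The addition may run stepwise, as a Mukaiyama–Michael attack of the dienol ether followed by loss of the silyl group instead of ring closure. The dienol ether may also hydrolyse in the wet acidic medium, the endo preference may be low (the C2 epimer would later steer the epoxidation to the wrong face), or the β-silyloxy aldehyde may lose silanol through its enamine. The fallback replaces iminium activation by Lewis-acid activation of a two-point-binding dienophile; it sets out from diene 5 and returns at aldehyde 8. Commercial (2E)-4-oxopent-2-enoic acid is converted with pivaloyl chloride and Et3N into (2E)-4-oxopent-2-enoic pivalic anhydride F1, and F1 acylates 1,3-oxazolidin-2-one in the presence of LiCl to give 3-[(2E)-4-oxopent-2-enoyl]-1,3-oxazolidin-2-one F2. F2 and 5 are combined under catalysis by the Cu(SbF6)2 complex of 2,2′-(propane-2,2-diyl)bis(4-tert-butyl-4,5-dihydro-1,3-oxazole), using the ligand enantiomer that exposes the Re face at the α-carbon. Chelation of divalent copper by both imide carbonyls again makes the acetyl-bearing carbon the electrophilic one and should give the imide cycloadduct F3. EtSLi converts F3 into the S-ethyl thioester F4, and Fukuyama reduction (Et3SiH, Pd/C) of F4 gives 8.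

2. Step 6. Proton exchange may convert the terminal enolate into the internal one, which would expel the β-senecioate (E1cB), and the base may also deprotonate the senecioate at its γ-methyl groups. The fallback removes both problems by changing the order of events; it sets out from alcohol 11 and returns at triflate 15. Compound 11 is silylated (TESOTf, 2,6-lutidine) to the C3 triethylsilyl ether F5. Enol triflation of F5 under the same conditions (KN(SiMe3)2, then PhNTf2) gives the C3-O-triethylsilyl alkenyl triflate F6. Selective cleavage of the triethylsilyl ether in F6 (PPTS, MeOH, 0 °C) gives the C3-hydroxy alkenyl triflate F7, and F7 is acylated with 12 (pyridine, DMAP cat., CH2Cl2) to give 15.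

3. Step 8. Facial selectivity at the aldehyde may be poor if the ligand is mismatched with the ring stereocentres, and the β,γ-unsaturated aldehyde may isomerise. The fallback sets the carbinol centre by reduction instead of by C–C bond formation; it sets out from 15 and 17 and returns at 19. The coupling is run without the chiral ligand (CrCl2, NiCl2 cat., DMF) to give 19 together with its (3R)-carbinol epimer F8. The mixture of 19 and F8 is oxidised with Dess–Martin periodinane to the C3′ enone F9. Corey–Bakshi–Shibata reduction of F9 with the (R)-2-methyl oxazaborolidine and catecholborane at −78 °C, the alkenyl group acting as the large substituent, should give 19.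

**Further compounds**

F1 | step 3 | (2E)-4-oxopent-2-enoic pivalic anhydride | CC(=O)/C=C/C(=O)OC(=O)C(C)(C)C
F2 | step 3 | 3-[(2E)-4-oxopent-2-enoyl]-1,3-oxazolidin-2-one | CC(=O)/C=C/C(=O)N1CCOC1=O
F3 | step 3 | 3-{[(1S,2S,6R)-6-acetyl-2-[(tert-butyldimethylsilyl)oxy]-3-methylcyclohex-3-en-1-yl]carbonyl}-1,3-oxazolidin-2-one | CC(=O)[C@@H]1CC=C(C)[C@@H](O[Si](C)(C)C(C)(C)C)[C@H]1C(=O)N1CCOC1=O
F4 | step 3 | S-ethyl (1S,2S,6R)-6-acetyl-2-[(tert-butyldimethylsilyl)oxy]-3-methylcyclohex-3-ene-1-carbothioate | CC(=O)[C@@H]1CC=C(C)[C@@H](O[Si](C)(C)C(C)(C)C)[C@H]1C(=O)SCC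
F5 | step 6 | 1-[(1S,2S,3S,4R,6S)-2-[(tert-butyldimethylsilyl)oxy]-1-methyl-3-[(triethylsilyl)oxy]-7-oxabicyclo[4.1.0]heptan-4-yl]ethan-1-one | CC(=O)[C@@H]1C[C@@H]2O[C@]2(C)[C@@H](O[Si](C)(C)C(C)(C)C)[C@H]1O[Si](CC)(CC)CC
F6 | step 6 | 1-[(1S,2S,3S,4R,6S)-2-[(tert-butyldimethylsilyl)oxy]-1-methyl-3-[(triethylsilyl)oxy]-7-oxabicyclo[4.1.0]heptan-4-yl]ethenyl trifluoromethanesulfonate | C=C(OS(=O)(=O)C(F)(F)F)[C@@H]1C[C@@H]2O[C@]2(C)[C@@H](O[Si](C)(C)C(C)(C)C)[C@H]1O[Si](CC)(CC)CC
F7 | step 6 | 1-[(1S,2S,3S,4R,6S)-2-[(tert-butyldimethylsilyl)oxy]-3-hydroxy-1-methyl-7-oxabicyclo[4.1.0]heptan-4-yl]ethenyl trifluoromethanesulfonate | C=C(OS(=O)(=O)C(F)(F)F)[C@@H]1C[C@@H]2O[C@]2(C)[C@@H](O[Si](C)(C)C(C)(C)C)[C@H]1O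
F8 | step 8 | (1S,2S,3S,4S,6S)-2-[(tert-butyldimethylsilyl)oxy]-4-[(3R)-3-hydroxy-6-methylhepta-1,5-dien-2-yl]-1-methyl-7-oxabicyclo[4.1.0]heptan-3-yl 3-methylbut-2-enoate | C=C([C@@H](CC=C(C)C)O)[C@@H]1C[C@@H]2O[C@]2(C)[C@@H](O[Si](C)(C)C(C)(C)C)[C@H]1OC(=O)C=C(C)C
F9 | step 8 | (1S,2S,3S,4S,6S)-2-[(tert-butyldimethylsilyl)oxy]-1-methyl-4-(6-methyl-3-oxohepta-1,5-dien-2-yl)-7-oxabicyclo[4.1.0]heptan-3-yl 3-methylbut-2-enoate | C=C(C(=O)CC=C(C)C)[C@@H]1C[C@@H]2O[C@]2(C)[C@@H](O[Si](C)(C)C(C)(C)C)[C@H]1OC(=O)C=C(C)C
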